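The theta run, charged with 750 mM of reagent where the eta run had 250 mM and otherwise the same, holds 2.26 times the product of the eta run at 7.8 min, and we ask what that ratio says about where the catalyst waits.

| flask | starting material | reagent | free catalyst | time |
|---|---|---|---|---|
| eta | 250 mM | 250 mM | 20.0 mM |  |
| delta | 130 mM | 130 mM | 20.0 mM |  |
| beta | 250 mM | 250 mM | 30.0 mM |  |
| theta | 250 mM | 750 mM | 20.0 mM |  |
| gamma | 250 mM | 250 mM | 60.0 mM | 45 min |

| run | time / min | [product] / mM |
|---|---|---|
| eta run | 2.6 | 12.3 |
| eta run | 7.8 | 38.8 |
| eta run | 15 | 74.6 |
| eta run | 24 | 112.5 |
| eta run | 34 | 142.6 |
| eta run | 45 | 163.9 |
| delta run | 2.6 | 7.7 |
| delta run | 7.8 | 27.5 |
| delta run | 15 | 47.8 |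
| delta run | 24 | 68.0 |
| delta run | 34 | 81.5 |
| delta run | 45 | 89.5 |
| beta run | 2.6 | 16.6 |
| beta run | 7.8 | 59.4 |
| beta run | 15 | 106.9 |
| beta run | 24 | 150.5 |
| beta run | 34 | 178.1 |
| beta run | 45 | 194.4 |
| theta run | 2.6 | 27.8 |
| theta run | 7.8 | 87.5 |
| theta run | 15 | 152.6 |
| theta run | 24 | 191.5 |
| theta run | 34 | 212.8 |
| theta run | 45 | 218.2 |

(standard deviation of a reading: 0.8 mM)

- Overall: starting material + reagent -> product, with free catalyst as catalyst.
- Constant volume, constant temperature.
- Bound and free are read together.
- "The second partner" is reagent.
- An order is taken over about fifteen percent of the charge, up and down.

- order of the initial rate in [starting material], near the charge of the eta run, the rate being that where two percent of its starting material are product (one fixed amount of product, the same in the runs compared)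
- order of the initial rate in [reagent], near the charge of the eta run, the rate being that where two percent of its starting material are product
- the delta run starts with 120 mM less of starting material and of reagent than the eta run, and with no product. Compared where both hold the same amount of starting material, once fifteen percent of what the delta run was charged with has turned into product, is the delta run faster, slower or alike (within a tenth)?
- product in the gamma run at 45 min, as a share of the starting material charged

Suppose the catalyst first takes up starting material and then meets reagent; two extreme versions can then be solved in the head. In the first, reagent empties the loaded catalyst at once, so the rate has order one in starting material and zero in reagent. In the second, the catalyst stands loaded and waits, so the order is zero in starting material and one in reagent. Between these extremes the rate goes as reagent over reagent plus a fixed level, and the order in reagent is that level over the same sum. The theta ratio is above one but less than the factor of 3.00 in reagent, so the flask lies between them, and the ratio solves to 1260 mM. This is the crossover concentration, the reagent level at which emptying the loaded catalyst takes as long as the rest of the cycle. The eta charge lies below it, which gives an order in reagent of 0.835.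

Now we use the crossover on the delta run, charged with 130 mM of each partner. Reagent by itself should bring the delta run to 0.565 of the eta rate, yet at 7.8 min the delta run holds 0.709 of the eta product, which is more than reagent allows. The surplus must belong to the lower starting material, so our order in starting material, averaged between the two charges and read from same-time readings with their scatter, is −0.347. That is outside the bracket of the extremes. With one loaded form the two orders add to at least one, whether or not the loading runs back, but ours add to 0.488, so we commit to a flask in which extra starting material holds catalyst away from reagent.

The forecast gave 0.05 and 0.8 for the two orders, faster for the delta comparison and 88 % for the gamma run, holding that the “starting-material order is therefore close to zero”, where our order is negative.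

The simulation gives −0.33 in starting material, 0.75 in reagent, faster for the delta run, and 89.6 % for the gamma run.

    free catalyst + starting material ⇌ catalyst-substrate complex (6.960 /M/min, 0.8100 /min)
    catalyst-substrate complex + reagent → product + free catalyst (10.50 /M/min)
    catalyst-substrate complex + starting material ⇌ doubly bound catalyst, settled at all times (28.10 /M)
    free catalyst + product → spent catalyst + product (0.3480 /M/min)

At the eta charge, 7.03 doubly bound catalysts stand beside each catalyst-substrate complex, making the doubly bound form a resting state of substrate inhibition. The simulated run without that association proves the reason: the order in starting material rises from −0.33 to 0.63, and the order in reagent falls from 0.75 to 0.51. Read backwards through our rule, that lower reagent order gives a crossover of 265 mM, against the 1260 mM read from the theta run.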